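Ring B is opened at C7–C8 and C9–C10 (labdane numbering). These bonds flank the C8–C9 unit, whose substituents C17 and C11 can both be carbonyl carbons, so ring B is read as the Diels–Alder adduct of a fumaraldehydate dienophile with the diene C7=C6–C5=C10 of a 1-vinylcyclohexene that is ring A carrying the C4 gem-diester. One iminium-catalysed enantioselective cycloaddition closes ring B and sets C8, C9 and the quaternary C10; hydrogenation relays C10 to C5. The C11 aldehyde then becomes a vinyl handle, all three esters are reduced, and a B-alkyl Suzuki coupling attaches the butenolide.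

Key step: step 4

Remark: atoms are numbered as in labdanes (ring A = C1–C5 and C10, ring B = C5–C10, C17 on C8, C18 and C19 on C4, C20 on C10, side chain C11–C16); compounds 1, 2, 6 and 13 and all reagents are assumed to be purchasable.

**Step 1**
Reactants: 1 dimethyl malonate; 2 5-bromo-2-methylpent-1-ene
Product: 3 dimethyl 2-(4-methylpent-4-en-1-yl)propanedioate
Conditions: NaH, THF/DMF, 0 → 60 °C (2 equiv of 1)
Reagents that add atoms: none
Why: Malonic ester alkylation, in which the sodium enolate of 1 (in excess to suppress dialkylation) displaces the primary bromide of 2 by SN2; no stereocenter is formed.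

**Step 2**
Reactants: 3 dimethyl 2-(4-methylpent-4-en-1-yl)propanedioate
Product: 4 dimethyl 2-ethynyl-2-(4-methylpent-4-en-1-yl)propanedioate
Conditions: TMS-EBX (1.3 equiv), TBAF (1.3 equiv), THF, −78 °C → rt
Reagents that add atoms: 1-[(trimethylsilyl)ethynyl]-1,2-benziodoxol-3(1H)-one (TMS-EBX), C[Si](C)(C)C#CI1OC(=O)c2ccccc12
Why: Electrophilic α-ethynylation of a stabilised enolate with a hypervalent iodine alkyne-transfer reagent: fluoride desilylates the reagent and generates the malonate anion, which adds to the alkyne β-carbon and receives the ethynyl group after loss of 2-iodobenzoate and a 1,2-hydrogen shift, making C4 quaternary (not a stereocenter).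

**Step 3**
Reactants: 4 dimethyl 2-ethynyl-2-(4-methylpent-4-en-1-yl)propanedioate
Product: 5 dimethyl 2-ethenyl-3-methylcyclohex-2-ene-1,1-dicarboxylate
Conditions: second-generation Grubbs catalyst (H2IMes)(PCy3)Cl2Ru=CHPh (5 mol %), ethylene (1 atm), toluene, 80 °C
Reagents that add atoms: none
Why: Ring-closing enyne metathesis in the exo mode: the ruthenium methylidene adds to the terminal alkyne with ruthenium on the internal carbon C5 (the usual regiochemistry of enyne metathesis), and the vinylcarbene closes onto the 1,1-disubstituted alkene to give the tetrasubstituted C5=C10 ring olefin with the methylene unit transferred to C6.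

**Step 4**
Reactants: 5 dimethyl 2-ethenyl-3-methylcyclohex-2-ene-1,1-dicarboxylate; 6 ethyl (2E)-4-oxobut-2-enoate
Product: 9 6-ethyl 1,1-dimethyl (4aS,5R,6S)-5-formyl-4a-methyl-1,2,3,4,4a,5,6,7-octahydronaphthalene-1,1,6-tricarboxylate, via dienophile iminium chloride 7 (not isolated), via cycloadduct iminium chloride 8 (not isolated)
Conditions: (5S)-5-benzyl-2,2,3-trimethylimidazolidin-4-one hydrochloride (20 mol %), 6 (1.5 equiv), MeNO2/H2O 19:1, 0 °C → rt
Reagents that add atoms: water, O (hydrolysis of 8 returns the formyl oxygen)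
Why: The amine catalyst condenses with 6 to the (E)-iminium ion 7, whose lowered LUMO takes up diene 5 in a concerted but strongly asynchronous [4+2] cycloaddition in which the unsubstituted terminus C7 bonds to the iminium β-carbon C8 ahead of the C9–C10 bond, and hydrolysis of 8 releases 9 and the catalyst. The closest known reaction type is the enantioselective iminium-catalysed Diels–Alder reaction of (E)-β-substituted enals with open-chain and semicyclic dienes. Ring B is closed by an intermolecular [4π+2π] cycloaddition that is suprafacial on both partners, ring A acting only as the carrier of the diene. C8 and C9 should get their absolute configuration from the benzyl group of the catalyst, which blocks one face of 7 so that the diene adds to the Si face of both carbons, and their trans relation from the E geometry of 6. C10 is fixed relative to C9 by the exo placement of the iminium arm: at the tetrasubstituted terminus only the C9 hydrogen fits into the gap between C1 and C5, so C11 should end cis to the C10 methyl group. The step needs C7-to-C8 regiochemistry, secured because attack by C7 leaves allyl cation character on the tertiary C10 and meets the carbon made most electrophilic by the iminium ion, and it needs exo selectivity, secured by the C4 gem-diester and the ring methylene C1 that crowd the endo position at C9.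

**Step 5**
Reactants: 9 6-ethyl 1,1-dimethyl (4aS,5R,6S)-5-formyl-4a-methyl-1,2,3,4,4a,5,6,7-octahydronaphthalene-1,1,6-tricarboxylate
Product: 10 6-ethyl 1,1-dimethyl (4aR,5R,6S,8aS)-5-formyl-4a-methyldecahydronaphthalene-1,1,6-tricarboxylate
Conditions: H2 (10 bar), Pd/C, EtOAc, rt
Reagents that add atoms: none
Why: Heterogeneous syn-hydrogenation: the pseudo-axial C10 methyl group and the axial C4 ester shield one face of the C5=C6 olefin, so hydrogen should be delivered to the opposite face and H5 should end trans to the angular methyl group (trans-decalin), as in the reduction of 5-ene steroids; the formyl and ester groups are inert to neutral Pd/C.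

**Step 6**
Reactants: 10 6-ethyl 1,1-dimethyl (4aR,5R,6S,8aS)-5-formyl-4a-methyldecahydronaphthalene-1,1,6-tricarboxylate
Product: 11 6-ethyl 1,1-dimethyl (4aS,5R,6S,8aS)-5-ethenyl-4a-methyldecahydronaphthalene-1,1,6-tricarboxylate
Conditions: Ph3PCH3Br, KHMDS, THF, 0 °C; then 10, −78 °C → rt
Reagents that add atoms: methyltriphenylphosphonium bromide, C[P+](c1ccccc1)(c1ccccc1)c1ccccc1.[Br-]
Why: Wittig methylenation: the non-stabilised ylide adds to the aldehyde much faster than to the esters, and because C8 and C9 already carry their substituents equatorially the basic medium cannot erode them.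

**Step 7**
Reactants: 11 6-ethyl 1,1-dimethyl (4aS,5R,6S,8aS)-5-ethenyl-4a-methyldecahydronaphthalene-1,1,6-tricarboxylate
Product: 12 [(4aS,5R,6S,8aS)-5-ethenyl-4a-methyldecahydronaphthalene-1,1,6-triyl]trimethanol
Conditions: LiAlH4, THF, 0 °C → reflux; aqueous NaOH work-up
Reagents that add atoms: none
Why: Hydride reduction of all three esters to primary alcohols with LiAlH4; the isolated vinyl group and the four stereocenters are untouched.

**Step 8**
Reactants: 12 [(4aS,5R,6S,8aS)-5-ethenyl-4a-methyldecahydronaphthalene-1,1,6-triyl]trimethanol; 13 3-bromofuran-2(5H)-one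
Product: 15 3-{2-[(1R,2S,4aS,8aS)-2,5,5-tris(hydroxymethyl)-8a-methyldecahydronaphthalen-1-yl]ethyl}furan-2(5H)-one, via tetraborylated alkylborane 14 (not isolated)
Conditions: 9-BBN (4.5 equiv), THF, 0 °C → rt; then 13, PdCl2(dppf) (5 mol %), AsPh3, Cs2CO3, DMF/H2O, rt; aqueous work-up
Reagents that add atoms: none
Why: One-pot hydroboration and B-alkyl Suzuki–Miyaura coupling: three equivalents of 9-BBN are consumed by the hydroxyl groups as borinates and the fourth adds anti-Markovnikov to the vinyl group to give 14, whose primary alkyl group is transferred to the alkenylpalladium bromide formed by oxidative addition of zerovalent palladium to 13, making C12–C13 without touching any stereocenter; the O–B bonds hydrolyse on work-up.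

**Compound list**

1 | dimethyl malonate | COC(=O)CC(=O)OC | starting material
2 | 5-bromo-2-methylpent-1-ene | CC(=C)CCCBr | starting material
3 | dimethyl 2-(4-methylpent-4-en-1-yl)propanedioate | COC(=O)C(CCCC(C)=C)C(=O)OC | intermediate
4 | dimethyl 2-ethynyl-2-(4-methylpent-4-en-1-yl)propanedioate | COC(=O)C(C#C)(CCCC(C)=C)C(=O)OC | intermediate
5 | dimethyl 2-ethenyl-3-methylcyclohex-2-ene-1,1-dicarboxylate | COC(=O)C1(C(=O)OC)CCCC(C)=C1C=C | intermediate
6 | ethyl (2E)-4-oxobut-2-enoate | CCOC(=O)/C=C/C=O | starting material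
7 | (5S)-5-benzyl-1-[(2E)-4-ethoxy-4-oxobut-2-en-1-ylidene]-2,2,3-trimethyl-4-oxoimidazolidin-1-ium chloride | CCOC(=O)/C=C/C=[N+]1\[C@@H](Cc2ccccc2)C(=O)N(C)C1(C)C.[Cl-] | intermediate
8 | (5S)-5-benzyl-1-{[(1R,2S,8aS)-2-(ethoxycarbonyl)-5,5-bis(methoxycarbonyl)-8a-methyl-1,2,3,5,6,7,8,8a-octahydronaphthalen-1-yl]methylidene}-2,2,3-trimethyl-4-oxoimidazolidin-1-ium chloride | C[C@@]12CCCC(C(=O)OC)(C(=O)OC)C1=CC[C@H](C(=O)OCC)[C@H]2C=[N+]3[C@@H](Cc4ccccc4)C(=O)N(C)C3(C)C.[Cl-] | intermediate
9 | 6-ethyl 1,1-dimethyl (4aS,5R,6S)-5-formyl-4a-methyl-1,2,3,4,4a,5,6,7-octahydronaphthalene-1,1,6-tricarboxylate | C[C@@]12CCCC(C(=O)OC)(C(=O)OC)C1=CC[C@H](C(=O)OCC)[C@H]2C=O | intermediate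
10 | 6-ethyl 1,1-dimethyl (4aR,5R,6S,8aS)-5-formyl-4a-methyldecahydronaphthalene-1,1,6-tricarboxylate | C[C@@]12CCCC(C(=O)OC)(C(=O)OC)[C@H]1CC[C@H](C(=O)OCC)[C@H]2C=O | intermediate
11 | 6-ethyl 1,1-dimethyl (4aS,5R,6S,8aS)-5-ethenyl-4a-methyldecahydronaphthalene-1,1,6-tricarboxylate | C[C@@]12CCCC(C(=O)OC)(C(=O)OC)[C@H]1CC[C@H](C(=O)OCC)[C@H]2C=C | intermediate
12 | [(4aS,5R,6S,8aS)-5-ethenyl-4a-methyldecahydronaphthalene-1,1,6-triyl]trimethanol | C[C@@]12CCCC(CO)(CO)[C@H]1CC[C@H](CO)[C@H]2C=C | intermediate
13 | 3-bromofuran-2(5H)-one | O=C1OCC=C1Br | starting material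
14 | B-alkyl-9-borabicyclo[3.3.1]nonane from 12 carrying three O-(9-borabicyclo[3.3.1]nonan-9-yl) groups | C[C@@]12CCCC(COB3C4CCCC3CCC4)(COB3C4CCCC3CCC4)[C@H]1CC[C@H](COB3C4CCCC3CCC4)[C@H]2CCB3C4CCCC3CCC4 | intermediate
15 | 3-{2-[(1R,2S,4aS,8aS)-2,5,5-tris(hydroxymethyl)-8a-methyldecahydronaphthalen-1-yl]ethyl}furan-2(5H)-one | C[C@@]12CCCC(CO)(CO)[C@H]1CC[C@H](CO)[C@H]2CCC1=CCOC1=O | target

Total step count: 8. Longest linear sequence: 8 steps (1 → 15); 6 and 13 are purchased.

**Steps most likely to fail**

Step 4. The hindered, twisted diene may add too slowly to the iminium ion, so that decomposition of the dienophile takes over. The exo and facial discrimination may also be low, which would erode the configuration of C10 relative to C8 and C9. The fallback replaces catalyst control by auxiliary control under Lewis-acid activation; it sets out from 5 and comes back at 9. The dienophile (4S)-4-benzyl-3-[(2E)-4-ethoxy-4-oxobut-2-enoyl]-1,3-oxazolidin-2-one F1 is made from monoethyl fumarate and (4S)-4-benzyl-1,3-oxazolidin-2-one (PivCl, Et3N, LiCl). It is combined with 5 under Et2AlCl in CH2Cl2 at −78 °C (Evans asymmetric Diels–Alder reaction). The chelated imide is much more electrophilic than 7, its benzyl group blocks the Re face at C9, and the same steric argument should keep the acyl group exo, giving the imide cycloadduct F2. LiSEt in THF at 0 °C should convert it into the S-ethyl thioester F3 with release of the auxiliary. Fukuyama reduction (Et3SiH, Pd/C, acetone) should then return 9.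

Step 5. Hydrogen uptake at the trisubstituted olefin between two quaternary carbons may stall, and forcing it may reduce the formyl group or lower the facial selectivity. The fallback changes from surface hydrogenation to a radical hydrogen-atom-transfer reduction under thermodynamic control; it sets out from 9 and comes back at 10. HC(OMe)3 with PPTS in MeOH should give the dimethyl acetal of 9 F4. Mn(dpm)3, PhSiH3 and t-BuOOH in i-PrOH at rt should reduce the olefin through the tertiary C5 radical, which takes up hydrogen axially and should give the trans-fused dimethyl acetal of 10 F5. Aqueous HCl in THF should return 10.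

Step 8. The hydroxyl groups consume borane and may give poorly soluble borinates, so that hydroboration stays incomplete. The aqueous base needed for transmetalation may also degrade the bromobutenolide before it couples. The fallback masks the hydroxyl groups and forms C12–C13 by a base-free Negishi coupling; it sets out from 12 and comes back at 15. TBSCl and imidazole in DMF should give the tris(tert-butyldimethylsilyl) ether of 12 F6. 9-BBN followed by NaOH/H2O2 should give the C12 primary alcohol F7. I2, PPh3 and imidazole should give the C12 iodide F8. Zinc insertion (Zn dust, LiCl, THF) and coupling with 13 under Pd(OAc)2/SPhos should give the tris(tert-butyldimethylsilyl) ether of 15 F9. HF·pyridine in THF should release 15.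

**Further compounds**

F1 | step 4 | (4S)-4-benzyl-3-[(2E)-4-ethoxy-4-oxobut-2-enoyl]-1,3-oxazolidin-2-one | CCOC(=O)/C=C/C(=O)N1[C@@H](Cc2ccccc2)COC1=O
F2 | step 4 | 6-ethyl 1,1-dimethyl (4aS,5R,6S)-5-{[(4S)-4-benzyl-2-oxo-1,3-oxazolidin-3-yl]carbonyl}-4a-methyl-1,2,3,4,4a,5,6,7-octahydronaphthalene-1,1,6-tricarboxylate | C[C@@]12CCCC(C(=O)OC)(C(=O)OC)C1=CC[C@H](C(=O)OCC)[C@H]2C(=O)N3[C@@H](Cc4ccccc4)COC3=O
F3 | step 4 | 6-ethyl 1,1-dimethyl (4aS,5R,6S)-5-[(ethylsulfanyl)carbonyl]-4a-methyl-1,2,3,4,4a,5,6,7-octahydronaphthalene-1,1,6-tricarboxylate | C[C@@]12CCCC(C(=O)OC)(C(=O)OC)C1=CC[C@H](C(=O)OCC)[C@H]2C(=O)SCC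
F4 | step 5 | 6-ethyl 1,1-dimethyl (4aS,5R,6S)-5-(dimethoxymethyl)-4a-methyl-1,2,3,4,4a,5,6,7-octahydronaphthalene-1,1,6-tricarboxylate | C[C@@]12CCCC(C(=O)OC)(C(=O)OC)C1=CC[C@H](C(=O)OCC)[C@H]2C(OC)OC
F5 | step 5 | 6-ethyl 1,1-dimethyl (4aR,5R,6S,8aS)-5-(dimethoxymethyl)-4a-methyldecahydronaphthalene-1,1,6-tricarboxylate | C[C@@]12CCCC(C(=O)OC)(C(=O)OC)[C@H]1CC[C@H](C(=O)OCC)[C@H]2C(OC)OC
F6 | step 8 | tris(tert-butyldimethylsilyl) ether of 12 | C[C@@]12CCCC(CO[Si](C)(C)C(C)(C)C)(CO[Si](C)(C)C(C)(C)C)[C@H]1CC[C@H](CO[Si](C)(C)C(C)(C)C)[C@H]2C=C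
F7 | step 8 | 2-[(1R,2S,4aS,8aS)-2,5,5-tris({[tert-butyl(dimethyl)silyl]oxy}methyl)-8a-methyldecahydronaphthalen-1-yl]ethan-1-ol | C[C@@]12CCCC(CO[Si](C)(C)C(C)(C)C)(CO[Si](C)(C)C(C)(C)C)[C@H]1CC[C@H](CO[Si](C)(C)C(C)(C)C)[C@H]2CCO
F8 | step 8 | C12 iodide from F7 (2-iodoethyl side chain) | C[C@@]12CCCC(CO[Si](C)(C)C(C)(C)C)(CO[Si](C)(C)C(C)(C)C)[C@H]1CC[C@H](CO[Si](C)(C)C(C)(C)C)[C@H]2CCI
F9 | step 8 | tris(tert-butyldimethylsilyl) ether of 15 | C[C@@]12CCCC(CO[Si](C)(C)C(C)(C)C)(CO[Si](C)(C)C(C)(C)C)[C@H]1CC[C@H](CO[Si](C)(C)C(C)(C)C)[C@H]2CCC1=CCOC1=O
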